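Compound numbers used below are those of the steps and of the compound list that follows them.

## Analysis of the target

Target 35 (CNP0192589.0) is an achiral pentacyclic flavone. Ring A is a fully substituted benzene, ring C the 4-pyranone and ring B a 4′,5′-dimethoxyphenyl ring. Ring D is a 2,2-dimethyl-2H-pyran fused angularly to ring A through O7 and C8. Ring E is a seven-membered oxepine that ties C3 to C2′ through a CH2–C(=CMe2)–O bridge.

There is no stereocentre, and the exocyclic alkene of ring E ends in two methyl groups, so there is no alkene geometry to set. The whole problem is one of regiochemistry.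

Going round ring A, C8a carries O1, C8 the vinyl carbon of ring D, C7 the oxygen of ring D, C6 a prenyl group, C5 a methoxy group and C4a the carbonyl carbon. Four kinds of substituent must therefore each be put on one defined carbon.

The sensitive groups are the tetrasubstituted enol ether of ring E (acid), the styrene-like alkene of ring D and the prenyl alkene (acid, electrophiles, oxidants), and the 5-methoxy group peri to the carbonyl (Lewis acids).

The hard points are the angular rather than linear fusion of ring D, the prenyl group between two oxygens, and the closure of ring E at a hindered, fully substituted alkenyl carbon.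

The strategy rests on the triad C7–C8–C8a of ring A, which carries O, C and O in a row. The aryl–O and neighbouring aryl–C bonds of ring D, next to a further oxygenated carbon, are what an aldehyde leaves when it adds across an aryne flanked by an oxygen substituent.

## Retrosynthetic reasoning

**Ring E (35 to 34).** The aryl–O–vinyl bond is cut first, giving phenol 34 with a 2-bromoprenyl chain on C3. The enol ether is the most acid-labile group, so it is made last and under basic conditions. The alkenyl bromide fixes the double bond in the exocyclic position, which a ketone-based closure would not. The forward reaction must join a phenoxide to a tetrasubstituted alkenyl bromide in a seven-membered ring.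

**Ring C and the C3 chain (34 to 33 to 32 to 29 and 31).** Removing the allyl group from the ring-B oxygen leads back to 33. Opening the pyranone at O1–C2 gives the 2-substituted 1,3-diketone 32. Cutting the C3–CH2 bond gives diketone 29 and the allylic dibromide 31, made from allene 30. The central carbon of a 1,3-diketone is a soft nucleophile exactly at the future C3, so the side chain goes in under mild base. The ring-B oxygen stays protected so that only the ring-A phenol can close ring C.

**Diketone (29 to 28 to 23 and 26).** The C–C bond between the ring-A acetyl group and the ring-B carbonyl comes from an intramolecular acyl transfer in ester 28. Ester 28 is cut at the ester bond into acetophenone 23 and acid 26. Acid 26 comes from 24 through 25. The allyl ether is chosen because it survives strong base and the acid of the cyclodehydration.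

**Ring-A substituents (23 to 22 to 20 to 18 to 15 to 14 to 13).** The acetyl group at chromene C6 and the prenyl group at chromene C8 are each placed by directed metalation. A bulky silyl ether on the C5 oxygen (15) leaves only C8, between the methoxy group and the ring oxygen, open for the first metalation. After exchange to an acetal (20) the last free position, between acetal and methoxy, is metalated and acylated. Friedel–Crafts acylation is avoided because the chromene and prenyl alkenes would not survive it. The phenol 14 comes from triflate 13.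

**Key disconnection (13 to 8 and 9).** Ring D is cut at C8a–O, C4a–C4 and O–CMe2 (chromene numbering), which gives an aryne and 3-methylbut-2-enal 9. The aryne precursor 8 is symmetric, so only one aryne can form. The surviving triflate marks the oxygen that becomes O1. One step therefore fixes the angular fusion and the O/C/O triad that a phenol–enal condensation would deliver as a mixture.

**Aryne precursor (8 to 6 to 2 to 1).** The two triflates come from the two phenols of 5-methoxyresorcinol 1, and the silyl group from metalation between two carbamates (2 to 6). Carbamates are used because they are removed by base. Acid-labile directing groups would put the C–Si bond on this very electron-rich ring at risk of protodesilylation.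

## Alternatives that were turned down

**Alternative 1:** The C3–C4 bond of ring C is disconnected. Aldehyde A2 is a ring-A benzaldehyde whose ortho oxygen carries a propargylic carbon bearing ring B and an alkyne that ends in the bromoalkene. A thiazolium salt and K2CO3 would turn the aldehyde into an acyl anion equivalent that adds to the near alkyne carbon. DBU would then shift the exocyclic double bond into the ring to give flavone A1.

- For it: ring C and the complete C3 side chain arise in one operation without acid. On this point it is stronger than the chosen route, which needs rearrangement, alkylation and an acidic cyclodehydration.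
- Against it: the aldehyde sits between a methoxy group and an ether oxygen on an electron-rich ring, which is unfavourable for forming the acyl anion equivalent. The acceptor is an unactivated alkyne conjugated to a bromoalkene. A2 needs a doubly activated (benzylic and propargylic) ether on a hindered phenol, which ionises easily.
- Comparison: it still needs a ring-A/ring-D building block of defined regiochemistry and says nothing about how to get it. The chosen strategy supplies that block and puts its risk at step 4 on simple material rather than on a late, crowded intermediate.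

**Alternative 2:** The C6–CH2 bond and ring D are disconnected from bis-ether A4. In A4 rings B, C and E are complete, and O5 and O7 carry 1,1-dimethylallyl and 1,1-dimethylpropargyl groups. Heating in N,N-diethylaniline would move the allyl group to C6 by aromatic Claisen rearrangement, giving the prenyl group. The propargyl ether would give the pyran at C8 by Claisen rearrangement, 1,5-hydrogen shift and oxa-6π closure. The product A3 then needs O-methylation to reach 35.

- For it: three bonds and a ring form without reagents, and the step count is clearly lower than in the chosen route. If the allyl shift is the faster one, C6 is filled first and the propargyl group is forced to C8.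
- Against it: that outcome depends on relative rates, not on structure. The propargyl ether has both C6 and C8 open, so a linear pyran is possible. The tertiary allyl ether on the hydrogen-bonded, hindered O5 is hard to make and loses isoprene on heating. The enol ether of ring E must survive about 200 °C. A hindered, chelated phenol must be methylated at the end.
- Comparison: the chosen strategy is longer, but each ring-A substituent is placed by a reaction with one possible outcome.

**Alternative 3:** Ring C is disconnected into three pieces at C4a–C4, C4–C3 and O1–C2: iodophenol A6, carbon monoxide and alkyne A7. PdCl2(PPh3)2 in Et2NH under CO would give an ynone by oxidative addition, CO insertion and alkynylation. Amine-mediated 6-endo closure would then give flavone A5.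

- For it: it is the most convergent way to ring C. One step replaces acetylation, esterification, rearrangement and cyclodehydration, and it avoids acid. Here it is stronger than the chosen route.
- Against it: the iodide lies between a hydroxyl and a methoxy group on a very electron-rich ring, so oxidative addition to zerovalent palladium and acyl formation are slow. 5-exo closure to an aurone competes. A6 must be made by iodination in the presence of two reactive alkenes. A5 has hydrogen at C3, so the side chain would need a later metalation of the flavone.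
- Comparison: the diketone 29 of the chosen route offers a nucleophilic carbon at C3 under mild base. Like alternative 1, this alternative leaves the ring-A/ring-D regiochemistry unsolved, which the aryne step settles.

Key step: step 4

Remark: bromination of 30 is taken to give, after allylic equilibration, the primary allylic dibromide 31; its tertiary allylic isomer would alkylate by SN2′ to the same product.

## Route

Step 1
Reactants: 1 5-methoxyresorcinol
Product: 2 5-methoxy-1,3-phenylene bis(isopropylcarbamate)
Conditions: i-PrNCO (2.4 equiv), Et3N (cat.), CH2Cl2, rt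
Reagents that add atoms: isopropyl isocyanate, CC(C)N=C=O
Why: Base-catalysed addition of both phenols to the isocyanate (carbamoylation). The N-isopropyl carbamate is a strong ortho-directing group that can later be removed by base, which matters because an arylsilane on this electron-rich ring would not survive acidic deprotection.

Step 2
Reactants: 2 5-methoxy-1,3-phenylene bis(isopropylcarbamate)
Product: 6 5-methoxy-2-(trimethylsilyl)-1,3-phenylene bis(isopropylcarbamate), via N-silylated biscarbamate 3 (not isolated), via aryllithium 4 (not isolated), via C-silylated N-silyl biscarbamate 5 (not isolated)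
Conditions: TBSOTf (2.1 equiv), TMEDA, Et2O, 0 °C → rt; n-BuLi, TMEDA, −78 °C; Me3SiCl, −78 °C → rt; aq. NaHSO4
Reagents that add atoms: chlorotrimethylsilane, C[Si](C)(C)Cl
Why: In situ N-silylation masks both N–H groups, and directed ortho-metalation then takes place at C2, the only position flanked by two carbamates (a stronger cooperative effect than carbamate plus methoxy). Silyl quench and aqueous NaHSO4 work-up, which strips the N-silyl groups, give 6.

Step 3
Reactants: 6 5-methoxy-2-(trimethylsilyl)-1,3-phenylene bis(isopropylcarbamate)
Product: 8 5-methoxy-2-(trimethylsilyl)-1,3-phenylene bis(trifluoromethanesulfonate), via silylresorcinol 7 (not isolated)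
Conditions: DBU, Et2NH, MeCN, 40 °C; then PhNTf2, rt
Reagents that add atoms: N-phenylbis(trifluoromethanesulfonimide), O=S(=O)(N(c1ccccc1)S(=O)(=O)C(F)(F)F)C(F)(F)F
Why: DBU cleaves the N–H carbamates by E1cB elimination and Et2NH scavenges the isocyanate. The bis-phenolate is triflated in the same flask, so the acid-sensitive silylresorcinol 7 is never isolated.

Step 4
Reactants: 8 5-methoxy-2-(trimethylsilyl)-1,3-phenylene bis(trifluoromethanesulfonate); 9 3-methylbut-2-enal
Product: 13 7-methoxy-2,2-dimethyl-2H-chromen-5-yl trifluoromethanesulfonate, via aryne 10 (not isolated), via benzoxete 11 (not isolated), via ortho-quinone methide 12 (not isolated)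
Conditions: CsF (3 equiv), 9 (5 equiv), MeCN, 0 °C → rt, slow addition of 8
Reagents that add atoms: none
Why: Fluoride attacks silicon and expels one of the two equivalent triflates, so only aryne 10 can form. The carbonyl oxygen of 9 adds to the aryne carbon remote from the remaining triflate, because the triflyloxy group distorts the triple bond toward that carbon and stabilises by induction the aryl anion that develops next to it. The anion then closes onto the adjacent oxocarbenium carbon, a four-membered ionic ring closure (formal [2+2]) that gives benzoxete 11. Benzoxete 11 opens by a retro-4π electrocyclic step to ortho-quinone methide 12, and ring D closes by thermal disrotatory oxa-6π electrocyclisation of this 1-oxatriene, which joins O to CMe2 and restores the arene. The closest known reaction type is the fluoride-induced annulation of arynes with α,β-unsaturated aldehydes to 2H-chromenes, combined with the known generation of 3-(triflyloxy)arynes from 2-silyl-1,3-bis(triflates). No stereocentre remains, since the one in 11 is lost on ring opening. The step needs oxygen to add distal to the triflate and the anion to close faster than it expels triflate; the inductive pull of the triflate secures the first and the intramolecular collapse of the ion pair the second, while slow addition of 8 to excess 9 keeps the aryne from reacting with itself or with product.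

Step 5
Reactants: 13 7-methoxy-2,2-dimethyl-2H-chromen-5-yl trifluoromethanesulfonate
Product: 14 7-methoxy-2,2-dimethyl-2H-chromen-5-ol
Conditions: Et4NOH (aq.), 1,4-dioxane, rt
Reagents that add atoms: none
Why: Hydroxide attacks the sulfonyl sulfur (S–O cleavage) and releases the phenolate. The chromene is stable to these mild basic conditions.

Step 6
Reactants: 14 7-methoxy-2,2-dimethyl-2H-chromen-5-ol
Product: 15 triisopropyl[(7-methoxy-2,2-dimethyl-2H-chromen-5-yl)oxy]silane
Conditions: i-Pr3SiCl, imidazole, DMF, rt
Reagents that add atoms: chlorotriisopropylsilane, CC(C)[Si](Cl)(C(C)C)C(C)C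
Why: Standard O-silylation. The bulky, weakly coordinating silyl ether shields C6 and leaves C8 as the only position open to directed metalation.

Step 7
Reactants: 15 triisopropyl[(7-methoxy-2,2-dimethyl-2H-chromen-5-yl)oxy]silane
Product: 18 triisopropyl{[7-methoxy-2,2-dimethyl-8-(3-methylbut-2-enyl)-2H-chromen-5-yl]oxy}silane, via aryllithium 16 (not isolated), via arylcopper 17 (not isolated)
Conditions: n-BuLi, THF, 0 °C; CuBr·SMe2, −78 °C; prenyl bromide, −78 °C → rt
Reagents that add atoms: 1-bromo-3-methylbut-2-ene (prenyl bromide), CC(C)=CCBr
Why: Directed ortho-metalation at C8, between the methoxy group and the ring oxygen. Transmetalation to monovalent copper makes the allylic substitution α-selective, so the linear prenyl group results.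

Step 8
Reactants: 18 triisopropyl{[7-methoxy-2,2-dimethyl-8-(3-methylbut-2-enyl)-2H-chromen-5-yl]oxy}silane
Product: 20 7-methoxy-5-(methoxymethoxy)-2,2-dimethyl-8-(3-methylbut-2-enyl)-2H-chromene, via chromenol 19 (not isolated)
Conditions: Bu4NF, THF, 0 °C; then i-Pr2NEt, MeOCH2Cl, 0 °C → rt
Reagents that add atoms: chloromethyl methyl ether, COCCl
Why: Fluoride desilylation gives the phenolate, which is alkylated in the same flask (Williamson-type ether formation). The acetal is the directing group for the second metalation.

Step 9
Reactants: 20 7-methoxy-5-(methoxymethoxy)-2,2-dimethyl-8-(3-methylbut-2-enyl)-2H-chromene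
Product: 22 1-[7-methoxy-5-(methoxymethoxy)-2,2-dimethyl-8-(3-methylbut-2-enyl)-2H-chromen-6-yl]ethanone, via aryllithium 21 (not isolated)
Conditions: n-BuLi, THF, 0 °C; MeC(O)N(OMe)Me, −78 °C → rt; H2O
Reagents that add atoms: N-methoxy-N-methylacetamide, CON(C)C(C)=O
Why: Directed ortho-metalation at the last free ring position, between acetal and methoxy. Acylation by the N-methoxy-N-methylamide stops at the ketone because the chelated tetrahedral adduct holds until work-up.

Step 10
Reactants: 22 1-[7-methoxy-5-(methoxymethoxy)-2,2-dimethyl-8-(3-methylbut-2-enyl)-2H-chromen-6-yl]ethanone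
Product: 23 1-[5-hydroxy-7-methoxy-2,2-dimethyl-8-(3-methylbut-2-enyl)-2H-chromen-6-yl]ethanone
Conditions: 2 M HCl, MeOH, 40 °C
Reagents that add atoms: none
Why: Acid-catalysed acetal exchange with methanol, made easy by the ortho acyl group. The prenyl group has no neighbouring free hydroxyl to cyclise onto, and the acyl group lowers the electron density of the chromene, so mild acid is tolerated.

Step 11
Reactants: 24 2-hydroxy-4,5-dimethoxybenzoic acid
Product: 25 allyl 2-(allyloxy)-4,5-dimethoxybenzoate
Conditions: allyl bromide (2.5 equiv), K2CO3, DMF, 60 °C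
Reagents that add atoms: allyl bromide, C=CCBr
Why: Double O-alkylation of carboxylate and phenolate (Williamson ether synthesis and ester alkylation).

Step 12
Reactants: 25 allyl 2-(allyloxy)-4,5-dimethoxybenzoate
Product: 26 2-(allyloxy)-4,5-dimethoxybenzoic acid
Conditions: LiOH, THF/MeOH/H2O, rt; then 1 M HCl
Reagents that add atoms: lithium hydroxide (its oxygen becomes the acid OH), [Li+].[OH-]
Why: Saponification of the ester. The aryl allyl ether is inert to hydroxide.

Step 13
Reactants: 23 1-[5-hydroxy-7-methoxy-2,2-dimethyl-8-(3-methylbut-2-enyl)-2H-chromen-6-yl]ethanone; 26 2-(allyloxy)-4,5-dimethoxybenzoic acid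
Product: 28 6-acetyl-7-methoxy-2,2-dimethyl-8-(3-methylbut-2-enyl)-2H-chromen-5-yl 2-(allyloxy)-4,5-dimethoxybenzoate, via acid chloride 27 (not isolated)
Conditions: 26, (COCl)2, DMF (cat.), CH2Cl2, 0 °C → rt; then 23, Et3N, DMAP (cat.), CH2Cl2, rt
Reagents that add atoms: none
Why: Acid chloride formation followed by DMAP-catalysed acylation of the hydrogen-bonded phenol. The allyl ether tolerates the HCl formed, which an acetal on the ring-B oxygen would not.

Step 14
Reactants: 28 6-acetyl-7-methoxy-2,2-dimethyl-8-(3-methylbut-2-enyl)-2H-chromen-5-yl 2-(allyloxy)-4,5-dimethoxybenzoate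
Product: 29 1-[2-(allyloxy)-4,5-dimethoxyphenyl]-3-[5-hydroxy-7-methoxy-2,2-dimethyl-8-(3-methylbut-2-enyl)-2H-chromen-6-yl]propane-1,3-dione
Conditions: LiN(SiMe3)2 (3 equiv), THF, −78 °C → rt; then dilute HCl, 0 °C
Reagents that add atoms: none
Why: Baker–Venkataraman rearrangement. The methyl ketone enolate attacks the neighbouring ester carbonyl in a six-membered transition state and the phenolate is expelled; formation of the stabilised diketonate drives the reaction.

Step 15
Reactants: 30 3-methylbuta-1,2-diene
Product: 31 1,2-dibromo-3-methylbut-2-ene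
Conditions: Br2, CH2Cl2, −78 °C → rt
Reagents that add atoms: bromine, BrBr
Why: Electrophilic addition of bromine to the allene. Allylic equilibration favours the primary bromide with the tetrasubstituted alkene.

Step 16
Reactants: 29 1-[2-(allyloxy)-4,5-dimethoxyphenyl]-3-[5-hydroxy-7-methoxy-2,2-dimethyl-8-(3-methylbut-2-enyl)-2H-chromen-6-yl]propane-1,3-dione; 31 1,2-dibromo-3-methylbut-2-ene
Product: 32 1-[2-(allyloxy)-4,5-dimethoxyphenyl]-2-(2-bromo-3-methylbut-2-enyl)-3-[5-hydroxy-7-methoxy-2,2-dimethyl-8-(3-methylbut-2-enyl)-2H-chromen-6-yl]propane-1,3-dione (racemic)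
Conditions: K2CO3, acetone, rt
Reagents that add atoms: none
Why: C-alkylation of the 1,3-diketonate, a soft carbon nucleophile, by the allylic bromide; the alkenyl bromide does not react. The new stereocentre is formed as a racemate and becomes sp2 in the next step.

Step 17
Reactants: 32 1-[2-(allyloxy)-4,5-dimethoxyphenyl]-2-(2-bromo-3-methylbut-2-enyl)-3-[5-hydroxy-7-methoxy-2,2-dimethyl-8-(3-methylbut-2-enyl)-2H-chromen-6-yl]propane-1,3-dione
Product: 33 2-[2-(allyloxy)-4,5-dimethoxyphenyl]-3-(2-bromo-3-methylbut-2-enyl)-5-methoxy-8,8-dimethyl-6-(3-methylbut-2-enyl)-4H,8H-pyrano[2,3-f]chromen-4-one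
Conditions: TsOH·H2O (cat.), MeCN, 60 °C
Reagents that add atoms: none
Why: Acid-catalysed cyclodehydration. The ring-A phenol adds to the ring-B ketone (6-exo-trig hemiketal) and water is lost to give the pyranone. Only the ring-A phenol is free, so ring C can close in one direction only.

Step 18
Reactants: 33 2-[2-(allyloxy)-4,5-dimethoxyphenyl]-3-(2-bromo-3-methylbut-2-enyl)-5-methoxy-8,8-dimethyl-6-(3-methylbut-2-enyl)-4H,8H-pyrano[2,3-f]chromen-4-one
Product: 34 3-(2-bromo-3-methylbut-2-enyl)-2-(2-hydroxy-4,5-dimethoxyphenyl)-5-methoxy-8,8-dimethyl-6-(3-methylbut-2-enyl)-4H,8H-pyrano[2,3-f]chromen-4-one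
Conditions: Pd(PPh3)4 (5 mol%), morpholine, THF, rt
Reagents that add atoms: none
Why: Tsuji–Trost-type deallylation. Zerovalent palladium ionises the aryl allyl ether and morpholine traps the π-allyl complex. At room temperature the hindered tetrasubstituted alkenyl bromide is slow to undergo oxidative addition.

Step 19
Reactants: 34 3-(2-bromo-3-methylbut-2-enyl)-2-(2-hydroxy-4,5-dimethoxyphenyl)-5-methoxy-8,8-dimethyl-6-(3-methylbut-2-enyl)-4H,8H-pyrano[2,3-f]chromen-4-one
Product: 35 target CNP0192589.0
Conditions: CuI (20 mol%), 1,10-phenanthroline (40 mol%), Cs2CO3, toluene, 110 °C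
Reagents that add atoms: none
Why: Ullmann-type intramolecular O-vinylation. The copper phenoxide couples with the alkenyl bromide and closes ring E in a 7-exo sense with the double bond held exocyclic. No geometry issue arises because the alkene ends in two methyl groups, and the basic conditions spare the new enol ether.

## Compound list

1 | 5-methoxyresorcinol | COc1cc(O)cc(O)c1 | starting material
2 | 5-methoxy-1,3-phenylene bis(isopropylcarbamate) | COc1cc(OC(=O)NC(C)C)cc(OC(=O)NC(C)C)c1 | intermediate
3 | 5-methoxy-1,3-phenylene bis[N-(tert-butyldimethylsilyl)-N-isopropylcarbamate] (not isolated) | COc1cc(OC(=O)N(C(C)C)[Si](C)(C)C(C)(C)C)cc(OC(=O)N(C(C)C)[Si](C)(C)C(C)(C)C)c1 | intermediate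
4 | 2-lithio derivative of 3 (not isolated) | COc1cc(OC(=O)N(C(C)C)[Si](C)(C)C(C)(C)C)c([Li])c(OC(=O)N(C(C)C)[Si](C)(C)C(C)(C)C)c1 | intermediate
5 | 2-(trimethylsilyl) derivative of 3 (not isolated) | COc1cc(OC(=O)N(C(C)C)[Si](C)(C)C(C)(C)C)c([Si](C)(C)C)c(OC(=O)N(C(C)C)[Si](C)(C)C(C)(C)C)c1 | intermediate
6 | 5-methoxy-2-(trimethylsilyl)-1,3-phenylene bis(isopropylcarbamate) | COc1cc(OC(=O)NC(C)C)c([Si](C)(C)C)c(OC(=O)NC(C)C)c1 | intermediate
7 | 5-methoxy-2-(trimethylsilyl)benzene-1,3-diol (in the flask as its amidinium bis-phenolate, not isolated) | COc1cc(O)c([Si](C)(C)C)c(O)c1 | intermediate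
8 | 5-methoxy-2-(trimethylsilyl)-1,3-phenylene bis(trifluoromethanesulfonate) | COc1cc(OS(=O)(=O)C(F)(F)F)c([Si](C)(C)C)c(OS(=O)(=O)C(F)(F)F)c1 | intermediate
9 | 3-methylbut-2-enal | CC(C)=CC=O | starting material
10 | 5-methoxy-3-(triflyloxy)benzyne (not isolated) | COC1=CC#CC(OS(=O)(=O)C(F)(F)F)=C1 | intermediate
11 | 5-methoxy-2-(2-methylprop-1-enyl)-2H-benzoxet-3-yl triflate, racemic (not isolated) | COc1cc(OS(=O)(=O)C(F)(F)F)c2c(c1)OC2C=C(C)C | intermediate
12 | (6Z)-3-methoxy-6-(3-methylbut-2-enylidene)-5-(triflyloxy)cyclohexa-2,4-dien-1-one (not isolated) | COC1=CC(=O)/C(=C\C=C(C)C)C(OS(=O)(=O)C(F)(F)F)=C1 | intermediate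
13 | 7-methoxy-2,2-dimethyl-2H-chromen-5-yl trifluoromethanesulfonate | COc1cc(OS(=O)(=O)C(F)(F)F)c2C=CC(C)(C)Oc2c1 | intermediate
14 | 7-methoxy-2,2-dimethyl-2H-chromen-5-ol | COc1cc(O)c2C=CC(C)(C)Oc2c1 | intermediate
15 | triisopropyl[(7-methoxy-2,2-dimethyl-2H-chromen-5-yl)oxy]silane | COc1cc(O[Si](C(C)C)(C(C)C)C(C)C)c2C=CC(C)(C)Oc2c1 | intermediate
16 | 8-lithio derivative of 15 (not isolated) | COc1cc(O[Si](C(C)C)(C(C)C)C(C)C)c2C=CC(C)(C)Oc2c1[Li] | intermediate
17 | 8-cuprio derivative of 15 (not isolated) | COc1cc(O[Si](C(C)C)(C(C)C)C(C)C)c2C=CC(C)(C)Oc2c1[Cu] | intermediate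
18 | triisopropyl{[7-methoxy-2,2-dimethyl-8-(3-methylbut-2-enyl)-2H-chromen-5-yl]oxy}silane | COc1cc(O[Si](C(C)C)(C(C)C)C(C)C)c2C=CC(C)(C)Oc2c1CC=C(C)C | intermediate
19 | 7-methoxy-2,2-dimethyl-8-(3-methylbut-2-enyl)-2H-chromen-5-ol (in the flask as its tetrabutylammonium phenolate, not isolated) | COc1cc(O)c2C=CC(C)(C)Oc2c1CC=C(C)C | intermediate
20 | 7-methoxy-5-(methoxymethoxy)-2,2-dimethyl-8-(3-methylbut-2-enyl)-2H-chromene | COc1cc(OCOC)c2C=CC(C)(C)Oc2c1CC=C(C)C | intermediate
21 | 6-lithio derivative of 20 (not isolated) | COc1c([Li])c(OCOC)c2C=CC(C)(C)Oc2c1CC=C(C)C | intermediate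
22 | 1-[7-methoxy-5-(methoxymethoxy)-2,2-dimethyl-8-(3-methylbut-2-enyl)-2H-chromen-6-yl]ethanone | COc1c(C(C)=O)c(OCOC)c2C=CC(C)(C)Oc2c1CC=C(C)C | intermediate
23 | 1-[5-hydroxy-7-methoxy-2,2-dimethyl-8-(3-methylbut-2-enyl)-2H-chromen-6-yl]ethanone | COc1c(C(C)=O)c(O)c2C=CC(C)(C)Oc2c1CC=C(C)C | intermediate
24 | 2-hydroxy-4,5-dimethoxybenzoic acid | COc1cc(O)c(C(=O)O)cc1OC | starting material
25 | allyl 2-(allyloxy)-4,5-dimethoxybenzoate | C=CCOC(=O)c1cc(OC)c(OC)cc1OCC=C | intermediate
26 | 2-(allyloxy)-4,5-dimethoxybenzoic acid | OC(=O)c1cc(OC)c(OC)cc1OCC=C | intermediate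
27 | 2-(allyloxy)-4,5-dimethoxybenzoyl chloride (not isolated) | ClC(=O)c1cc(OC)c(OC)cc1OCC=C | intermediate
28 | 6-acetyl-7-methoxy-2,2-dimethyl-8-(3-methylbut-2-enyl)-2H-chromen-5-yl 2-(allyloxy)-4,5-dimethoxybenzoate | COc1c(C(C)=O)c(OC(=O)c3cc(OC)c(OC)cc3OCC=C)c2C=CC(C)(C)Oc2c1CC=C(C)C | intermediate
29 | 1-[2-(allyloxy)-4,5-dimethoxyphenyl]-3-[5-hydroxy-7-methoxy-2,2-dimethyl-8-(3-methylbut-2-enyl)-2H-chromen-6-yl]propane-1,3-dione | COc1c(C(=O)CC(=O)c3cc(OC)c(OC)cc3OCC=C)c(O)c2C=CC(C)(C)Oc2c1CC=C(C)C | intermediate
30 | 3-methylbuta-1,2-diene | CC(C)=C=C | starting material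
31 | 1,2-dibromo-3-methylbut-2-ene | CC(C)=C(Br)CBr | intermediate
32 | 1-[2-(allyloxy)-4,5-dimethoxyphenyl]-2-(2-bromo-3-methylbut-2-enyl)-3-[5-hydroxy-7-methoxy-2,2-dimethyl-8-(3-methylbut-2-enyl)-2H-chromen-6-yl]propane-1,3-dione (racemic) | COc1c(C(=O)C(CC(Br)=C(C)C)C(=O)c3cc(OC)c(OC)cc3OCC=C)c(O)c2C=CC(C)(C)Oc2c1CC=C(C)C | intermediate
33 | 2-[2-(allyloxy)-4,5-dimethoxyphenyl]-3-(2-bromo-3-methylbut-2-enyl)-5-methoxy-8,8-dimethyl-6-(3-methylbut-2-enyl)-4H,8H-pyrano[2,3-f]chromen-4-one | C=CCOc1cc(OC)c(OC)cc1-c1oc2c3C=CC(C)(C)Oc3c(CC=C(C)C)c(OC)c2c(=O)c1CC(Br)=C(C)C | intermediate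
34 | 3-(2-bromo-3-methylbut-2-enyl)-2-(2-hydroxy-4,5-dimethoxyphenyl)-5-methoxy-8,8-dimethyl-6-(3-methylbut-2-enyl)-4H,8H-pyrano[2,3-f]chromen-4-one | Oc1cc(OC)c(OC)cc1-c1oc2c3C=CC(C)(C)Oc3c(CC=C(C)C)c(OC)c2c(=O)c1CC(Br)=C(C)C | intermediate
35 | CNP0192589.0: the 5-methoxy-8,8-dimethyl-6-(3-methylbut-2-enyl)pyrano[2,3-f]chromen-4-one whose C3 and C2′ are bridged by CH2–C(=CMe2)–O (ring E), ring B carrying 4′,5′-dimethoxy groups | COc1cc2c(cc1OC)-c1oc3c4c(c(CC=C(C)C)c(OC)c3c(=O)c1CC(=C(C)C)O2)OC(C)(C)C=C4 | target

## Step count and least certain steps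

Total step count: 19. Longest linear sequence: 16 steps (steps 1 to 10, 13, 14 and 16 to 19). Steps 11 and 12 (ring-B acid) and step 15 (dibromide) are side branches.

**Step 4 (key step).** The aryl anion formed when the aldehyde oxygen adds lies ortho to the remaining triflate. It may expel that triflate before the four-membered ring closes, which would start a second aryne and lead to oligomers. The enolisable aldehyde may also be deprotonated at its γ-methyl group by fluoride or by the aryl anion. Fallback: leave the aryne route and condense 1 directly with 9 (ethylenediammonium diacetate, toluene, reflux; Knoevenagel-type condensation followed by oxa-6π closure). Attack at the carbon between the two hydroxyls gives chromenol 14 directly. Attack at the other activated carbon gives the regioisomer 5-methoxy-2,2-dimethyl-2H-chromen-7-ol F1, which has to be separated. The route is rejoined at 14, so steps 1 to 5 are replaced, at the cost of regiocontrol.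

**Step 19.** Coupling at the tetrasubstituted alkenyl bromide in a seven-membered ring may be slower than base-induced loss of HBr from the side chain toward an allene, or than simple decomposition of the copper phenoxide. Fallback: from 34, change from the copper manifold to C–O reductive elimination at palladium (Pd2(dba)3, t-BuXPhos, K3PO4, toluene, 100 °C). Here oxidative addition of zerovalent palladium into the C–Br bond comes first and the phenoxide is joined in the reductive elimination. This gives 35 directly and makes no new compound (F0).

**Step 16.** Alkylation may occur at the phenolate oxygen or at the diketonate oxygen, or twice at carbon, in place of single C-alkylation. Fallback: from 29, close ring C first (TsOH·H2O, MeCN, 60 °C) to the 3-unsubstituted flavone 2-[2-(allyloxy)-4,5-dimethoxyphenyl]-5-methoxy-8,8-dimethyl-6-(3-methylbut-2-enyl)-4H,8H-pyrano[2,3-f]chromen-4-one F2. Then deprotonate C3 with LiN(i-Pr)2 in THF at −78 °C and alkylate the 3-lithioflavone with 31. The route is rejoined at 33.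

**Step 7.** Metalation may compete at C6 next to the silyl ether, and the arylcopper may attack the γ-carbon of prenyl bromide and give the branched 1,1-dimethylallyl isomer. Fallback: from 15, by way of 16 and 17, trap with allyl bromide, which has no α/γ ambiguity, to give triisopropyl{[8-allyl-7-methoxy-2,2-dimethyl-2H-chromen-5-yl]oxy}silane F3. Then convert allyl to prenyl by cross-metathesis with 2-methylbut-2-ene (second-generation Grubbs catalyst, RuCl2(=CHPh)(H2IMes)(PCy3), CH2Cl2, 40 °C). The hindered ring alkene of the chromene should not take part. The route is rejoined at 18.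

**Step 9.** The hindered aryllithium 21 may take a proton from the enolisable amide in place of adding to it, which returns 20. Fallback: from 21, quench with DMF to give 7-methoxy-5-(methoxymethoxy)-2,2-dimethyl-8-(3-methylbut-2-enyl)-2H-chromene-6-carbaldehyde F4. Add MeMgBr to give racemic 1-[7-methoxy-5-(methoxymethoxy)-2,2-dimethyl-8-(3-methylbut-2-enyl)-2H-chromen-6-yl]ethanol F5. Oxidise with Dess–Martin periodinane (NaHCO3, CH2Cl2). The route is rejoined at 22.

## Further compounds

F1 | step 4 | 5-methoxy-2,2-dimethyl-2H-chromen-7-ol | COc1cc(O)cc2OC(C)(C)C=Cc12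
F0 | step 19 | none | none
F2 | step 16 | 2-[2-(allyloxy)-4,5-dimethoxyphenyl]-5-methoxy-8,8-dimethyl-6-(3-methylbut-2-enyl)-4H,8H-pyrano[2,3-f]chromen-4-one | C=CCOc1cc(OC)c(OC)cc1-c1cc(=O)c2c(OC)c(CC=C(C)C)c3OC(C)(C)C=Cc3c2o1
F3 | step 7 | triisopropyl{[8-allyl-7-methoxy-2,2-dimethyl-2H-chromen-5-yl]oxy}silane | COc1cc(O[Si](C(C)C)(C(C)C)C(C)C)c2C=CC(C)(C)Oc2c1CC=C
F4 | step 9 | 7-methoxy-5-(methoxymethoxy)-2,2-dimethyl-8-(3-methylbut-2-enyl)-2H-chromene-6-carbaldehyde | COc1c(C=O)c(OCOC)c2C=CC(C)(C)Oc2c1CC=C(C)C
F5 | step 9 | 1-[7-methoxy-5-(methoxymethoxy)-2,2-dimethyl-8-(3-methylbut-2-enyl)-2H-chromen-6-yl]ethanol (racemic) | COc1c(C(C)O)c(OCOC)c2C=CC(C)(C)Oc2c1CC=C(C)C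
A1 | alternative 1 | 3-(2-bromo-3-methylbut-2-enyl)-2-[4,5-dimethoxy-2-(methoxymethoxy)phenyl]-5-methoxy-8,8-dimethyl-6-(3-methylbut-2-enyl)pyrano[2,3-f]chromen-4-one | COCOc1cc(OC)c(OC)cc1-c1oc2c3C=CC(C)(C)Oc3c(CC=C(C)C)c(OC)c2c(=O)c1CC(Br)=C(C)C
A2 | alternative 1 | 5-{[4-bromo-1-(4,5-dimethoxy-2-(methoxymethoxy)phenyl)-5-methylhex-4-en-2-yn-1-yl]oxy}-7-methoxy-2,2-dimethyl-8-(3-methylbut-2-enyl)-2H-chromene-6-carbaldehyde (racemic) | COCOc1cc(OC)c(OC)cc1C(C#CC(Br)=C(C)C)Oc1c(C=O)c(OC)c(CC=C(C)C)c2OC(C)(C)C=Cc12
A3 | alternative 2 | 5-O-demethyl target (5-hydroxy compound) | COc1cc2c(cc1OC)-c1oc3c4c(c(CC=C(C)C)c(O)c3c(=O)c1CC(=C(C)C)O2)OC(C)(C)C=C4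
A4 | alternative 2 | ring-B/C/E core carrying 5-O-(2-methylbut-3-en-2-yl) and 7-O-(2-methylbut-3-yn-2-yl) ethers | COc1cc2c(cc1OC)-c1oc3cc(OC(C)(C)C#C)cc(OC(C)(C)C=C)c3c(=O)c1CC(=C(C)C)O2
A5 | alternative 3 | 2-[4,5-dimethoxy-2-(methoxymethoxy)phenyl]-5-methoxy-8,8-dimethyl-6-(3-methylbut-2-enyl)pyrano[2,3-f]chromen-4-one | COCOc1cc(OC)c(OC)cc1-c1cc(=O)c2c(OC)c(CC=C(C)C)c3OC(C)(C)C=Cc3c2o1
A6 | alternative 3 | 6-iodo-7-methoxy-2,2-dimethyl-8-(3-methylbut-2-enyl)-2H-chromen-5-ol | COc1c(I)c(O)c2C=CC(C)(C)Oc2c1CC=C(C)C
A7 | alternative 3 | 1-ethynyl-4,5-dimethoxy-2-(methoxymethoxy)benzene | COCOc1cc(OC)c(OC)cc1C#C
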